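**Retrosynthetic overview**
1. Target ⇒ (2R,3R)-aromadendrin + prenyl bromide: the C7–O ether bond is made last.
2. Aromadendrin ⇒ racemic naringenin skeleton by forming the C3–O bond in a new enantioconvergent α-hydroxylation that sets C2 and C3 together.
3. Both rings of the flavanone are bought. No ring is built; the pyranone ring only opens and re-closes reversibly during step 2, which is what racemises C2.
4. The 4'- and 7-phenols are masked as TBS ethers for step 2; the chelated 5-OH is left free as the metal-binding handle.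

Assumption: commercial naringenin is taken as the racemate. For the new catalyst in step 2, the ligand enantiomer that gives the required sense of induction is found by trial.

**Step 1**
Reactants: 1 (±)-naringenin; 2 tert-butyldimethylsilyl chloride
Product: 3 (±)-4',7-bis-O-TBS-naringenin
Conditions: TBSCl (2.3 equiv), imidazole (5 equiv), DMF, 0 °C → rt, 3 h
Reagents that add atoms: tert-butyldimethylsilyl chloride, CC(C)(C)[Si](C)(C)Cl
Why: Silylation of phenols (TBSCl/imidazole) caps the two free phenols, while the 5-OH hydrogen-bonded to the C4 carbonyl stays free; no stereocentre is set.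

**Step 2**
Reactants: 3 (±)-4',7-bis-O-TBS-naringenin; 4 (±)-trans-3-phenyl-2-(phenylsulfonyl)oxaziridine (Davis oxaziridine)
Product: 7 (2R,3R)-aromadendrin, via ring-opened chalcone 5 (not isolated), via bis-silyl dihydroflavonol 6 (not isolated)
Conditions: Sc(OTf)3 (10 mol %), chiral N,N'-dioxide ligand PiPr2 (pipecolic acid/2,6-diisopropylanilide, 11 mol %, enantiomer chosen for the 2R,3R product), 2,6-lutidine (30 mol %), 4 Å MS, CH2Cl2, 0 °C, 4 (1.2 equiv) added over 8 h; then KHF2 (3 equiv), MeOH, rt, 2 h
Reagents that add atoms: (±)-trans-3-phenyl-2-(phenylsulfonyl)oxaziridine, O=S(=O)(c1ccccc1)N1OC1c1ccccc1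
Why: Proposed new method: the 5-OH/C4=O pair binds Sc(III) as a six-membered phenoxide–ketone chelate (as a β-keto ester would), which acidifies C3–H so that 2,6-lutidine gives a scandium enolate; this enolate reversibly expels O1 (retro-oxa-Michael to the symmetric chalcone 5 and re-closure), so C2 racemises on the catalyst, while the chiral pocket lets only the 2S enolate take oxygen from the oxaziridine at C3 anti to the 2-aryl group, forming the C3–O bond and fixing the 2,3-trans (2R,3R) configuration in a dynamic kinetic resolution (the 4'-O-silyl group blocks quinone-methide epimerisation of the product); the closest known reaction type is the chiral Lewis-acid-catalysed α-hydroxylation of β-keto esters and oxindoles with N-sulfonyloxaziridines, combined with the base-catalysed flavanone–chalcone equilibrium; KHF2 then cleaves both aryl silyl ethers.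

**Step 3**
Reactants: 7 (2R,3R)-aromadendrin; 8 prenyl bromide
Product: 9 7-prenyloxyaromadendrin
Conditions: prenyl bromide (1.1 equiv), K2CO3 (1.1 equiv), degassed acetone, Ar, rt, 12 h
Reagents that add atoms: prenyl bromide (1-bromo-3-methylbut-2-ene), CC(C)=CCBr
Why: Williamson ether synthesis: the 7-OH (para to the carbonyl, the most acidic OH) is the only one ionised by one equivalent of K2CO3, the 5-OH is chelated and the 3-OH and 4'-OH are much weaker acids, and the mild oxygen-free conditions leave C2 and C3 untouched.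

**Compound list**
1 | (±)-naringenin, rac-5,7-dihydroxy-2-(4-hydroxyphenyl)chroman-4-one | O=C1CC(c2ccc(O)cc2)Oc2cc(O)cc(O)c12 | starting material
2 | tert-butyldimethylsilyl chloride | CC(C)(C)[Si](C)(C)Cl | starting material
3 | (±)-4',7-bis-O-TBS-naringenin, rac-5-hydroxy-7-(TBSO)-2-[4-(TBSO)phenyl]chroman-4-one | CC(C)(C)[Si](C)(C)Oc1cc(O)c2c(c1)OC(c1ccc(O[Si](C)(C)C(C)(C)C)cc1)CC2=O | intermediate
4 | (±)-trans-3-phenyl-2-(phenylsulfonyl)oxaziridine (Davis oxaziridine) | O=S(=O)(c1ccccc1)N1OC1c1ccccc1 | starting material
5 | (E)-1-[2,6-dihydroxy-4-(TBSO)phenyl]-3-[4-(TBSO)phenyl]prop-2-en-1-one (ring-opened chalcone of 3, catalyst-bound) | CC(C)(C)[Si](C)(C)Oc1ccc(/C=C/C(=O)c2c(O)cc(O[Si](C)(C)C(C)(C)C)cc2O)cc1 | intermediate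
6 | (2R,3R)-4',7-bis-O-TBS-aromadendrin (2,3-trans) | CC(C)(C)[Si](C)(C)Oc1cc(O)c2c(c1)O[C@H](c1ccc(O[Si](C)(C)C(C)(C)C)cc1)[C@@H](O)C2=O | intermediate
7 | (2R,3R)-aromadendrin, (2R,3R)-3,5,7-trihydroxy-2-(4-hydroxyphenyl)chroman-4-one | Oc1cc(O)c2c(c1)O[C@H](c1ccc(O)cc1)[C@@H](O)C2=O | intermediate
8 | prenyl bromide, 1-bromo-3-methylbut-2-ene | CC(C)=CCBr | starting material
9 | 7-prenyloxyaromadendrin, (2R,3R)-3,5-dihydroxy-2-(4-hydroxyphenyl)-7-[(3-methylbut-2-en-1-yl)oxy]chroman-4-one | CC(C)=CCOc1cc(O)c2c(c1)O[C@H](c1ccc(O)cc1)[C@@H](O)C2=O | target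

**Total step count:** 3. **Longest linear sequence:** 3.

**Steps most likely to fail, in order of risk**

Step 2 is the new reaction and carries the most risk. Enolisation of the scandium chelate by lutidine may be too slow. Ring opening and re-closure may be slower than oxidation, which would leave a plain kinetic resolution with at most 50 % yield. The enolate may add to the sulfonimine by-product, and the level of induction may be poor. The fallback uses known chemistry, sets out from 1 and comes back at 7. Compound 1 is ring-opened and fully protected with NaH and MOMCl in DMF to give (E)-2',4',6',4-tetrakis(methoxymethoxy)chalcone F1. Juliá–Colonna epoxidation (poly-L-leucine, urea–H2O2, DBU, THF) gives the (αR,βS)-epoxide F2. HCl in MeOH at 50 °C removes the MOM groups, and the freed 2'-OH opens the epoxide at the benzylic carbon with inversion to give 7, which is recrystallised to full enantiopurity.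

Step 3 is second. The dihydroflavonol is base-sensitive: it can oxidise to the flavonol, epimerise at C2 through the 4'-phenoxide, or be alkylated at 4'-O as well. The fallback changes the order of events so that the chiral product is never alkylated; it sets out from 1 and comes back at 9. Compound 1 is prenylated first (prenyl bromide, K2CO3, acetone) to (±)-7-O-prenylnaringenin F3, and its 4'-OH is silylated (TBSCl, imidazole, DMF) to (±)-4'-O-TBS-7-O-prenylnaringenin F4. The step 2 hydroxylation is run on F4 to give the 4'-O-TBS ether of the target F5, which is not isolated, and KHF2 in MeOH releases 9.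

Step 1 is third. The 7-O-silyl ether, para to the carbonyl, may be too labile on isolation or under the Lewis acid of step 2. The fallback changes the protecting-group strategy to benzyl ethers removed by hydrogenolysis, possible because no alkene is present yet; it sets out from 1 and comes back at 7. Compound 1 is benzylated (BnBr 2.2 equiv, K2CO3, acetone, reflux) to (±)-4',7-di-O-benzylnaringenin F6. The hydroxylation of step 2, without the fluoride stage, gives (2R,3R)-4',7-di-O-benzylaromadendrin F7, and H2 with Pd/C in EtOAc gives 7.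

**Further compounds**
F1 | step 2 | (E)-1-[2,4,6-tris(methoxymethoxy)phenyl]-3-[4-(methoxymethoxy)phenyl]prop-2-en-1-one | COCOc1ccc(/C=C/C(=O)c2c(OCOC)cc(OCOC)cc2OCOC)cc1
F2 | step 2 | (αR,βS)-trans-epoxide of F1, [(2R,3S)-3-[4-(methoxymethoxy)phenyl]oxiran-2-yl][2,4,6-tris(methoxymethoxy)phenyl]methanone | O=C(c1c(OCOC)cc(OCOC)cc1OCOC)[C@@H]2O[C@H]2c3ccc(OCOC)cc3
F3 | step 3 | (±)-7-O-prenylnaringenin | CC(C)=CCOc1cc(O)c2c(c1)OC(c1ccc(O)cc1)CC2=O
F4 | step 3 | (±)-4'-O-TBS-7-O-prenylnaringenin | CC(C)=CCOc1cc(O)c2c(c1)OC(c1ccc(O[Si](C)(C)C(C)(C)C)cc1)CC2=O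
F5 | step 3 | (2R,3R)-4'-O-TBS-7-prenyloxyaromadendrin | CC(C)=CCOc1cc(O)c2c(c1)O[C@H](c1ccc(O[Si](C)(C)C(C)(C)C)cc1)[C@@H](O)C2=O
F6 | step 1 | (±)-4',7-di-O-benzylnaringenin | O=C1CC(c2ccc(OCc3ccccc3)cc2)Oc2cc(OCc3ccccc3)cc(O)c12
F7 | step 1 | (2R,3R)-4',7-di-O-benzylaromadendrin | c1ccc(COc2cc(O)c3c(c2)O[C@H](c2ccc(OCc4ccccc4)cc2)[C@@H](O)C3=O)cc1
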